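**Route in brief.** The pyrrole ring is bought, the benzene ring is built onto it by a light-driven ring closure of a dibromodiene, and the last bromine is put on C2 at the end. Compounds carry the numbers 1–16 used in the steps; 16 is the target.

## Analysis of the target

2,3,7-Tribromoindole (16) is a planar, achiral 1H-indole: a pyrrole ring (N1, C2, C3, C3a, C7a) fused along the C3a–C7a bond to a benzene ring (C3a, C4–C7, C7a). There are no stereocentres, so the problem is one of regiochemistry: bromine at C2 and C3 of the pyrrole ring and at C7, the benzene carbon next to the ring-fusion atom C7a and peri to N–H. C3 and then C2 are the positions an electrophile attacks first, so those two bromines are easy to place. C7 is the least accessible position of an indole towards electrophilic substitution, so its bromine has to be built in. The free N–H 2,3-dibromoindole unit is electron-rich and prone to oxidation, acid-induced decomposition and light-induced loss of bromine, so it should be made last and kept cold and dark. All three C–Br bonds are also open to halogen–metal exchange and to low-valent transition metals. The strategy rests on the fact that C7 is bonded to C7a: C7 can be the CBr2 end of a triene whose other end is a pyrrole α-carbon (the future C7a). Closing the C7–C7a bond then forms the benzene ring, one bromine stays on C7 and the other leaves as HBr.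

## Retrosynthetic reasoning

**C2–Br.** The C2–Br bond of 16 is cut first, leading back to 3,7-dibromoindole 15. With C3 blocked and the benzene ring deactivated by the C7 bromine, C2 is the one position an electrophilic bromine source should still attack readily. Placing this bond last keeps the labile N–H 2,3-dibromoindole out of every other step.

**N–H.** Indole 15 is traced to its N-Boc derivative 14. The carbamate is needed in the ring-forming step, and on an indole nitrogen it is an activated acyl group that mild base in methanol removes without touching aryl bromides.

**C7–C7a (the benzene ring).** In 14 the C7–C7a bond is cut and the benzene ring is opened to a triene. This is the key disconnection, and it is made at the bond that joins the hardest carbon (C7) to the ring fusion. It leads to Z-diene 12, a 3-bromopyrrole carrying a 4,4-dibromobuta-1,3-dienyl chain at C4. Forward, the pyrrole C4=C5 bond, the Z alkene and the CBr2 alkene must close by a six-electron electrocyclisation to dihydroindole 13, which aromatises by loss of HBr. One disconnection thus accounts for the ring, the C7 bromine and the aromatic oxidation level. Because 12 is the thermodynamically less favoured alkene isomer, it is not made as such; it is generated under the same light from the E-diene 11.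

**C=CBr2.** The dibromoalkene of 11 is cut to enal 9 and carbon tetrabromide 10. A dibromomethylene ylide converts an aldehyde into exactly this terminus, so both bromines of the future C7 come from one cheap reagent.

**C=C of the enal.** The alkene of 9 is cut to pyrrole aldehyde 7 and the formylmethylene ylide 8. This adds the two carbons that become C4 and C5 of the indole in one step and at the aldehyde oxidation level.

**Nitrogen substituent.** Carbamate 7 is traced to silyl pyrrole 4 and Boc anhydride 5 through the N–H pyrrole 6. The silyl group is needed to build the pyrrole substitution pattern but is too bulky to sit beside the C7 bromine of the indole. The carbamate is smaller, tempers the electron-rich pyrrole for the photochemical step, and can be removed at the end.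

**Pyrrole substituents.** The formyl group of 4 is cut to lithiopyrrole 3, which comes from dibromide 2 by exchange of one of two equivalent bromines. Dibromide 2 comes from the commercial silyl pyrrole 1, whose bulky silyl group steers both brominations to the β-positions. The bromine that remains on 4 is the C3 bromine of the target.

## Alternatives that were turned down

**Alternative 1:** The bonds C3a–C7a, C4–C5 and C6–C7 are cut together, so both rings come from the ynamide diyne A2 and acetylene A3. Forward, RhCl(PPh3)3 would join them in a [2+2+2] cycloaddition to the 7-silyl N-tosylindoline A1.
- For: the tether fixes the regiochemistry, the silyl group marks C7 unambiguously, and this cycloaddition type is well established. On the certainty of the key step this alternative is stronger than the chosen route.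
- Against: A1 has none of the three bromines and is at the indoline oxidation level. It would need ipso-bromodesilylation, removal of the sulfonyl group (its reductive cleavage is hard to reconcile with an aryl bromide), dehydrogenation and two further brominations. A2 itself takes several steps, and acetylene must be kept from oligomerising with the catalyst.
- Comparison: the route would be clearly longer. The chosen key step gives an aromatic indole with two bromines already in place.

**Alternative 2:** The C3–C3a bond is cut, leading to the enamino ester A5, the adduct of an ortho-bromoaniline and a propiolate ester. Forward, iodide-mediated anodic oxidation in an undivided cell would couple the enamine α-carbon with the only free ortho carbon to give the indole ester A4.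
- For: the C7 bromine is present from the first step, only one ortho position is open so the regiochemistry is fixed, and no metal catalyst is needed. On step count and cost of materials this alternative is stronger than the chosen route.
- Against: the C3 substituent of A4 is an ester, so a carbon has to be removed again by hydrolysis and bromodecarboxylation. The iodide mediator can also iodinate the electron-rich product.
- Comparison: the chosen route is longer but carries the C3 bromine from the start with no group to excise. It also builds the benzene ring from a diene terminus, which sets the halogen pattern without reference to what anilines are available.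

**Alternative 3:** The N1–C7a bond and the C7–Br bond are cut together, leading to the N-silyl fluorophenethylamine A7. Forward, t-BuLi would form the lithium amide, lithiate next to fluorine and generate an aryne; nitrogen adds to it and the resulting C7 aryllithium is trapped by an electrophilic bromine source to give the 7-bromoindoline A6.
- For: the ring bond and the C7 bromine are set in one operation with complete regiocontrol, and the sequence to the target would be shorter than the chosen one.
- Against: the step needs several equivalents of t-BuLi at low temperature, and the bromine source must outcompete the excess base. A6 is an indoline, so desilylation and dehydrogenation must come before any further bromination, since an indoline would brominate para to nitrogen.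
- Comparison: this alternative is stronger on length and on precedent. The chosen route avoids aryne and alkyllithium chemistry late in the sequence and reaches the indole oxidation level and the C3 bromine directly in its key step.

Key step: step 6

Remark on the chemistry: the Wittig and dibromoolefination steps are taken to give the E-diene 11. The Z-diene 12 that actually closes is generated from 11 by the same light in step 6 and is not isolated. Compounds 11 to 16 should be handled in amber glassware.

## Route

Step 1
Reactants: 1 1-(triisopropylsilyl)-1H-pyrrole
Product: 2 3,4-dibromo-1-(triisopropylsilyl)-1H-pyrrole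
Conditions: N-bromosuccinimide (2.0 equiv), THF, −78 °C to rt
Reagents that add atoms: N-bromosuccinimide, O=C1CCC(=O)N1Br
Why: Electrophilic aromatic bromination; the bulky silyl group shields both α-positions, so the two β-positions are brominated in turn, a standard entry to 3,4-dihalopyrroles.

Step 2
Reactants: 2 3,4-dibromo-1-(triisopropylsilyl)-1H-pyrrole
Product: 4 4-bromo-1-(triisopropylsilyl)-1H-pyrrole-3-carbaldehyde, via 3-bromo-4-lithio-1-(triisopropylsilyl)pyrrole 3 (not isolated)
Conditions: n-BuLi (1.05 equiv), THF, −78 °C; DMF, −78 °C to rt; aq. NH4Cl
Reagents that add atoms: N,N-dimethylformamide, CN(C)C=O (n-butyllithium, [Li]CCCC, supplies only the lithium of intermediate 3)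
Why: Bromine–lithium exchange on one of two equivalent C–Br bonds, followed by formylation of the pyrrolyllithium with DMF; the second exchange is disfavoured once the ring carries lithium, and the silyl group prevents migration of lithium to an α-position at low temperature.

Step 3
Reactants: 4 4-bromo-1-(triisopropylsilyl)-1H-pyrrole-3-carbaldehyde; 5 di-tert-butyl dicarbonate
Product: 7 tert-butyl 3-bromo-4-formyl-1H-pyrrole-1-carboxylate, via 4-bromo-1H-pyrrole-3-carbaldehyde 6 (not isolated)
Conditions: Bu4NF (1.1 equiv), THF, 0 °C; then Boc2O, DMAP (cat.), rt
Reagents that add atoms: di-tert-butyl dicarbonate (5), CC(C)(C)OC(=O)OC(=O)OC(C)(C)C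
Why: Protecting-group exchange; fluoride cleaves the N–Si bond to the pyrrolide of 6, which is acylated at nitrogen by Boc2O under DMAP catalysis, giving the smaller, electron-withdrawing carbamate needed beside the future C7 bromine and for the photochemical step.

Step 4
Reactants: 7 tert-butyl 3-bromo-4-formyl-1H-pyrrole-1-carboxylate; 8 (triphenylphosphoranylidene)acetaldehyde
Product: 9 tert-butyl 3-bromo-4-[(1E)-3-oxoprop-1-en-1-yl]-1H-pyrrole-1-carboxylate
Conditions: 8 (1.2 equiv), toluene, 80 °C
Reagents that add atoms: (triphenylphosphoranylidene)acetaldehyde (8), O=CC=P(c1ccccc1)(c1ccccc1)c1ccccc1
Why: Wittig olefination with a stabilised formylmethylene ylide, which should give the E-enal; only a small excess of ylide is used so that the product aldehyde is not homologated a second time.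

Step 5
Reactants: 9 tert-butyl 3-bromo-4-[(1E)-3-oxoprop-1-en-1-yl]-1H-pyrrole-1-carboxylate; 10 carbon tetrabromide
Product: 11 tert-butyl 3-bromo-4-[(1E)-4,4-dibromobuta-1,3-dien-1-yl]-1H-pyrrole-1-carboxylate
Conditions: CBr4, PPh3, Zn, CH2Cl2, rt; then 9, 0 °C to rt
Reagents that add atoms: carbon tetrabromide (10), BrC(Br)(Br)Br
Why: Ramirez (Corey–Fuchs) dibromoolefination; the ylide Ph3P=CBr2 is preformed with zinc so that no Ph3PBr2 or HBr is present to attack the carbamate, and it converts the aldehyde into the 1,1-dibromoalkene without touching the existing alkene.

Step 6
Reactants: 11 tert-butyl 3-bromo-4-[(1E)-4,4-dibromobuta-1,3-dien-1-yl]-1H-pyrrole-1-carboxylate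
Product: 14 tert-butyl 3,7-dibromo-1H-indole-1-carboxylate, via Z-diene 12 (not isolated), via 7,7-dibromo-7,7a-dihydroindole 13 (not isolated)
Conditions: hν (365 nm), K2CO3 (3 equiv), degassed MeCN (about 5 mM), 20 °C
Reagents that add atoms: none
Why: Proposed new method: light absorbed by the pyrrolyl diene first equilibrates the C1=C2 alkene of the side chain, so E-diene 11 feeds Z-diene 12, in which the pyrrole C4=C5 bond, the Z alkene and the CBr2 alkene form a hexatriene that can reach the s-cis,Z,s-cis shape. Excited-state conrotatory 6π electrocyclisation then joins the pyrrole α-carbon (future C7a) to the CBr2 carbon (future C7) and closes the six-membered carbocycle, giving dihydroindole 13. In 13 the hydrogen on C7a lies next to an allylic geminal dibromide, so loss of HBr (ionisation of one C7–Br bond to a bromine-stabilised allyl cation and loss of the C7a proton, or direct elimination assisted by K2CO3) should be fast and irreversible; it restores the pyrrole and creates the benzene ring, keeping the second bromine on C7 while the pyrrole bromine becomes C3–Br. The closest known reaction types are the photocyclisation of stilbenes and 1-arylbutadienes (Mallory reaction), in particular the non-oxidative variants in which a leaving group on the closing carbon is expelled as HX, and the thermal electrocyclisation of divinylpyrroles to indoles; a dibromomethylene terminus closing onto a pyrrole has not been shown. The only stereocentre formed, C7a of 13, is racemic and is erased by the elimination, so the sense of conrotation does not matter. The step needs site selectivity for the α-carbon over the brominated β-carbon C3, and this is secured because in an N-acylpyrrole the C4=C5 bond next to the side chain is the localised alkene that completes the triene, whereas closure at C3 would have to use the weak C3–C4 π-component and build a quaternary carbon. It also needs the C–Br bonds to survive: 365 nm light should be absorbed only in the long-wavelength tail of the extended diene chromophore and not by the isolated C–Br bonds or by product 14, the chain has no allylic hydrogen for sigmatropic shifts, and dilute, oxygen-free solution holds back [2+2] dimerisation and photo-oxidation.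

Step 7
Reactants: 14 tert-butyl 3,7-dibromo-1H-indole-1-carboxylate
Product: 15 3,7-dibromo-1H-indole
Conditions: K2CO3 (0.5 equiv), MeOH, rt
Reagents that add atoms: none
Why: Base-catalysed methanolysis of an indole N-carbamate; the Boc group on an indole nitrogen is an activated acyl group, here further strained by the neighbouring C7 bromine, and is transferred to methoxide while the aryl C–Br bonds are inert.

Step 8
Reactants: 15 3,7-dibromo-1H-indole
Product: 16 2,3,7-tribromo-1H-indole
Conditions: N-bromosuccinimide (1.0 equiv), THF, −78 to 0 °C, dark
Reagents that add atoms: N-bromosuccinimide, O=C1CCC(=O)N1Br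
Why: Electrophilic bromination of a 3-substituted indole; the electrophile adds at C3 to give a 3,3-dibromoindoleninium ion, one bromine shifts to C2 and loss of the C2 proton gives the 2,3-dibromide, while the benzene ring, deactivated by the C7 bromine, should react more slowly, so one equivalent at low temperature should stop at the target.

## Compound list

1 | 1-(triisopropylsilyl)-1H-pyrrole | CC(C)[Si](C(C)C)(C(C)C)n1cccc1 | starting material
2 | 3,4-dibromo-1-(triisopropylsilyl)-1H-pyrrole | CC(C)[Si](C(C)C)(C(C)C)n1cc(Br)c(Br)c1 | intermediate
3 | 3-bromo-4-lithio-1-(triisopropylsilyl)-1H-pyrrole | [Li]c1cn([Si](C(C)C)(C(C)C)C(C)C)cc1Br | intermediate (not isolated)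
4 | 4-bromo-1-(triisopropylsilyl)-1H-pyrrole-3-carbaldehyde | O=Cc1cn([Si](C(C)C)(C(C)C)C(C)C)cc1Br | intermediate
5 | di-tert-butyl dicarbonate | CC(C)(C)OC(=O)OC(=O)OC(C)(C)C | starting material
6 | 4-bromo-1H-pyrrole-3-carbaldehyde (formed as its tetrabutylammonium salt) | O=Cc1c[nH]cc1Br | intermediate (not isolated)
7 | tert-butyl 3-bromo-4-formyl-1H-pyrrole-1-carboxylate | CC(C)(C)OC(=O)n1cc(Br)c(C=O)c1 | intermediate
8 | (triphenylphosphoranylidene)acetaldehyde | O=CC=P(c1ccccc1)(c1ccccc1)c1ccccc1 | starting material
9 | tert-butyl 3-bromo-4-[(1E)-3-oxoprop-1-en-1-yl]-1H-pyrrole-1-carboxylate | CC(C)(C)OC(=O)n1cc(Br)c(/C=C/C=O)c1 | intermediate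
10 | carbon tetrabromide | BrC(Br)(Br)Br | starting material
11 | tert-butyl 3-bromo-4-[(1E)-4,4-dibromobuta-1,3-dien-1-yl]-1H-pyrrole-1-carboxylate | CC(C)(C)OC(=O)n1cc(Br)c(/C=C/C=C(Br)Br)c1 | intermediate
12 | tert-butyl 3-bromo-4-[(1Z)-4,4-dibromobuta-1,3-dien-1-yl]-1H-pyrrole-1-carboxylate | CC(C)(C)OC(=O)n1cc(Br)c(/C=C\C=C(Br)Br)c1 | intermediate (not isolated)
13 | tert-butyl 3,7,7-tribromo-7,7a-dihydro-1H-indole-1-carboxylate (racemic at C7a) | CC(C)(C)OC(=O)N1C=C(Br)C2=CC=CC(Br)(Br)C12 | intermediate (not isolated)
14 | tert-butyl 3,7-dibromo-1H-indole-1-carboxylate | CC(C)(C)OC(=O)n1cc(Br)c2cccc(Br)c12 | intermediate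
15 | 3,7-dibromo-1H-indole | Brc1c[nH]c2c(Br)cccc12 | intermediate
16 | 2,3,7-tribromo-1H-indole | Brc1[nH]c2c(Br)cccc2c1Br | target

## Step count and risk

Total step count: 8. Longest linear sequence: 8 steps (1 to 16); the route is fully linear.

**Step 6 (key step, proposed new method).**
- What may go wrong: photolytic cleavage of a vinylic C–Br bond of the dibromoalkene may compete with ring closure and lead to debromination and oligomers. Closure may also be slow, because the s-cis,Z,s-cis conformer must turn one bromine towards the pyrrole C5–H and is therefore twisted, so the mixture could stall at an E/Z photostationary state. Absorption at 365 nm may be too weak to drive the reaction.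
- Fallback (known reaction types, no light): it sets out from aldehyde 7. Stork–Zhao olefination with the ylide from (iodomethyl)triphenylphosphonium iodide and NaN(SiMe3)2 in THF at −78 °C should give the Z-vinyl iodide, tert-butyl 3-bromo-4-[(Z)-2-iodoethenyl]-1H-pyrrole-1-carboxylate F1. Sonogashira coupling of F1 with (trimethylsilyl)acetylene (Pd(PPh3)2Cl2, CuI, Et3N, rt) should react at the vinyl iodide only and give the silyl enyne, tert-butyl 3-bromo-4-[(1Z)-4-(trimethylsilyl)but-1-en-3-yn-1-yl]-1H-pyrrole-1-carboxylate F2. Treatment of F2 with AgF and N-bromosuccinimide in MeCN should exchange silicon for bromine to give the bromoalkyne, tert-butyl 3-bromo-4-[(1Z)-4-bromobut-1-en-3-yn-1-yl]-1H-pyrrole-1-carboxylate F3. InCl3 (cat.) in toluene at 80 °C should then bring about 6-endo-dig hydroarylation of the bromoalkyne by the pyrrole α-carbon without halide migration. This closes the same C7–C7a bond with bromine retained on C7 and comes back to the route at 14.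

**Step 4.**
- What may go wrong: a second Wittig homologation of the product enal to a dienal, because the product aldehyde is about as reactive as 7.
- Fallback: it sets out from 7 and uses a masked aldehyde, so the product cannot react again. Wittig reaction with the ylide from (1,3-dioxolan-2-ylmethyl)triphenylphosphonium bromide and NaN(SiMe3)2 in THF should give the vinyl dioxolane, tert-butyl 3-bromo-4-[2-(1,3-dioxolan-2-yl)ethenyl]-1H-pyrrole-1-carboxylate F4, as an E/Z mixture. Mild hydrolysis of F4 (1 M HCl, THF, rt) should release the enal and equilibrate it to the E isomer, returning to the route at 9.

**Step 8.**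
- What may go wrong: further bromination on the benzene ring (C5 or C6), or oxidative decomposition of the electron-rich N–H indole during bromination and isolation.
- Fallback: it sets out from 14 and replaces electrophilic substitution by directed metalation. LiN(i-Pr)2 in THF at −78 °C should deprotonate C2, which is acidified by the carbamate and the C3 bromine, and 1,2-dibromotetrachloroethane should brominate the C2 anion to give tert-butyl 2,3,7-tribromo-1H-indole-1-carboxylate F5. Cleavage of the carbamate of F5 with K2CO3 in MeOH comes back to the route at 16. The risk there is migration of bromine in the lithiated species, which the low temperature should hold back.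

Further compounds

F1 | step 6 | tert-butyl 3-bromo-4-[(Z)-2-iodoethenyl]-1H-pyrrole-1-carboxylate | CC(C)(C)OC(=O)n1cc(Br)c(/C=C\I)c1
F2 | step 6 | tert-butyl 3-bromo-4-[(1Z)-4-(trimethylsilyl)but-1-en-3-yn-1-yl]-1H-pyrrole-1-carboxylate | CC(C)(C)OC(=O)n1cc(Br)c(/C=C\C#C[Si](C)(C)C)c1
F3 | step 6 | tert-butyl 3-bromo-4-[(1Z)-4-bromobut-1-en-3-yn-1-yl]-1H-pyrrole-1-carboxylate | CC(C)(C)OC(=O)n1cc(Br)c(/C=C\C#CBr)c1
F4 | step 4 | tert-butyl 3-bromo-4-[2-(1,3-dioxolan-2-yl)ethenyl]-1H-pyrrole-1-carboxylate (E/Z mixture) | CC(C)(C)OC(=O)n1cc(Br)c(C=CC2OCCO2)c1
F5 | step 8 | tert-butyl 2,3,7-tribromo-1H-indole-1-carboxylate | CC(C)(C)OC(=O)n1c(Br)c(Br)c2cccc(Br)c12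
A1 | alternative 1 | 1-(4-methylbenzenesulfonyl)-7-(trimethylsilyl)indoline | Cc1ccc(cc1)S(=O)(=O)N1CCc2cccc([Si](C)(C)C)c21
A2 | alternative 1 | N-(but-3-yn-1-yl)-4-methyl-N-[(trimethylsilyl)ethynyl]benzenesulfonamide | Cc1ccc(cc1)S(=O)(=O)N(CCC#C)C#C[Si](C)(C)C
A3 | alternative 1 | acetylene | C#C
A4 | alternative 2 | ethyl 7-bromo-1H-indole-3-carboxylate | CCOC(=O)c1c[nH]c2c(Br)cccc12
A5 | alternative 2 | ethyl (2Z)-3-[(2-bromophenyl)amino]prop-2-enoate | CCOC(=O)/C=C\Nc1ccccc1Br
A6 | alternative 3 | 7-bromo-1-(tert-butyldimethylsilyl)indoline | CC(C)(C)[Si](C)(C)N1CCc2cccc(Br)c21
A7 | alternative 3 | N-(tert-butyldimethylsilyl)-2-(2-fluorophenyl)ethan-1-amine | CC(C)(C)[Si](C)(C)NCCc1ccccc1F
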